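**Plan**
1. Flavanone numbering is used. Unit 1 is benzo ring A, pyranone ring C and dimethoxyphenyl ring B (O1–C8a, C1'–C6'). Unit 2 is benzo ring D, pyranone ring F and syringyl ring E (O1''–C8a'', C1'''–C6'''). The halves meet at C2'–C8''.
2. Enabling feature: ring D is a phloroglucinol with three unlike oxygens (C5'' OH, C7'' OMe, C8a'' ether O of ring F) and holds ring B on C8'', between C7'' and C8a''. A 3-alkoxy vinylketene and an aryl methyl ynol ether deliver exactly this OH/aryl/OMe/H/OR/H sequence, so the fourfold ortho-substituted axis never has to be made by coupling.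
3. Cuts: O1–C2 and C2–C3 (ring C); O1''–C2'' and C2''–C3'' (ring F); C3''–C4'' and C4''–C4a'' (side chain on ring D); C8''–C8a'' and C6''–C7'' (ring D itself); last, the C2'–alkyne bond.
4. Forward: ring B bromide, aryl ynol ether, ring D by benzannulation, then C4'' set on C4a'' by phenol-directed formylation and grown to a β-ketoester. Knoevenagel condensation with the ring E aldehyde and closure of ring F follow. The ring B aldehyde is then unmasked, condensed with the ring A β-ketoester, ring C is closed, and three benzyl ethers are removed.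
5. Stereochemistry: C2'' and C2 are each set (S) by the same cinchona thiourea in an oxa-Michael addition to an alkylidene β-ketoester. Only neutral or weakly acidic steps follow each closure.

Key step: step 4

Assumption on the axis: the structure fixes C2 and C2'' (both S) but not the sense of the hindered C2'–C8'' axis. The axis forms racemic in step 4, both atropisomers are carried as diastereomers from step 10 on and parted by chromatography at the end, and either one answers to the structure given.
Assumption on the catalyst: in both closures whichever pseudo-enantiomer of the thiourea delivers the (S) series is taken. The sense is to be checked by circular dichroism on the first flavanone.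

Step 1
Reactants: 1 2-bromo-3,4-dimethoxybenzaldehyde
Product: 2 2-(2-bromo-3,4-dimethoxyphenyl)-1,3-dioxolane
Conditions: HOCH2CH2OH (3 equiv), TsOH·H2O (2 mol %), toluene, reflux, Dean–Stark
Reagents that add atoms: ethylene glycol, OCCO
Why: Acid-catalysed acetalisation with azeotropic removal of water; a cyclic acetal is chosen because the later C8a'' phenol sits six atoms from the acetal carbon, where an opened dioxolane simply recloses but an acyclic dimethyl acetal could lose methanol for good and tie phenol and aldehyde carbon into a benzo[c]chromene acetal.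

Step 2
Reactants: 2 2-(2-bromo-3,4-dimethoxyphenyl)-1,3-dioxolane; 3 chloroacetaldehyde dimethyl acetal
Product: 6 2-[3,4-dimethoxy-2-(methoxyethynyl)phenyl]-1,3-dioxolane, via lithium methoxyacetylide 4 (not isolated), via methoxyethynylzinc chloride 5 (not isolated)
Conditions: 3 (1.5 equiv), LiNEt2 (from Et2NH and n-BuLi, 4.6 equiv), THF, 0 °C; ZnCl2, 0 °C; then 2, Pd2(dba)3 (2.5 mol %), SPhos (10 mol %), THF, 50 °C; Et3N-washed silica
Reagents that add atoms: none
Why: Three equivalents of amide base strip HCl and MeOH from 3 and metalate the resulting methoxyacetylene, and the derived alkynylzinc chloride enters a Negishi coupling in which the bulky electron-rich phosphine lets zerovalent palladium insert into the hindered C–Br bond at a temperature the ynol ether tolerates.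

Step 3
Reactants: 7 3-ethoxycyclobut-2-en-1-one
Product: 8 3-(benzyloxy)cyclobut-2-en-1-one
Conditions: BnOH (3 equiv), PPTS (5 mol %), toluene, 45 °C, 150 mbar
Reagents that add atoms: benzyl alcohol, OCc1ccccc1
Why: Vinylogous transesterification by acid-catalysed addition–elimination at the β-carbon through the mixed 3,3-dialkoxycyclobutanone, driven by stripping ethanol and run well below the temperature at which the four-membered ring opens.

Step 4
Reactants: 6 2-[3,4-dimethoxy-2-(methoxyethynyl)phenyl]-1,3-dioxolane; 8 3-(benzyloxy)cyclobut-2-en-1-one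
Product: 13 5-(benzyloxy)-2-[6-(1,3-dioxolan-2-yl)-2,3-dimethoxyphenyl]-3-methoxyphenol, via vinylketene 9 (not isolated), via vinylcyclobutenone 10 (not isolated), via dienylketene 11 (not isolated), via cyclohexadienone 12 (not isolated)
Conditions: 6 (1.0 equiv), 8 (1.5 equiv), toluene (0.5 M), base-washed sealed tube, 110 °C then 145 °C; crude stirred with K2CO3, MeOH, rt (returns any phenol acylated by 9)
Reagents that add atoms: none
Why: Heating opens 8 by conrotatory four-electron cleavage of its C1–C4 bond to vinylketene 9, and the aryl-bearing carbon of 6, made nucleophilic by the methoxy group, attacks the ketene carbonyl carbon, so that a (2+2) cycloaddition gives vinylcyclobutenone 10 and with it the C8''–C8a'' and C6''–C7'' bonds. A second four-electron opening turns 10 into dienylketene 11, ring D then closes between C4a'' and C8a'' by disrotatory six-electron electrocyclisation to dienone 12, and enolisation gives phenol 13. The reaction type is the Danheiser benzannulation of cyclobutenones with alkoxy- and siloxyalkynes, established for resorcinol monoethers, although this pair (a vinylogous-ester cyclobutenone that should open more reluctantly, hence the higher final temperature, and an alkyne bearing a doubly ortho-substituted aryl group) has no direct counterpart. No stereocentre is created and the C2'–C8'' axis emerges racemic. The one selectivity required is the orientation of the ketene–alkyne cycloaddition; the donor polarisation of the ynol ether secures it and places ring B between the new OH and the OMe with OBn para to it, so the three oxygens of ring D emerge as OH, OMe and OBn without any sorting of protecting groups. The future biaryl bond is already present as an aryl–alkynyl bond at a linear carbon, so crowding builds only as aromatisation pays for it; the methyl ynol ether has no β-hydrogen for retro-ene loss of an alkene, and the neutral medium leaves the dioxolane alone.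

Step 5
Reactants: 13 5-(benzyloxy)-2-[6-(1,3-dioxolan-2-yl)-2,3-dimethoxyphenyl]-3-methoxyphenol
Product: 14 6-(benzyloxy)-3-[6-(1,3-dioxolan-2-yl)-2,3-dimethoxyphenyl]-2-hydroxy-4-methoxybenzaldehyde
Conditions: MgCl2 (anhydrous, 3 equiv), Et3N (6 equiv), (CH2O)n (10 equiv), THF, reflux; sat. aq NH4Cl
Reagents that add atoms: paraformaldehyde (as formaldehyde), C=O
Why: Casnati–Skattebøl ortho-formylation, in which the magnesium phenolate delivers formaldehyde only ortho to its oxygen, so with C8'' blocked only C4a'' reacts (the open para site C6'', which a Fries or Friedel–Crafts acylation could also reach, is not addressed) under basic conditions that spare dioxolane and benzyl ether.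

Step 6
Reactants: 14 6-(benzyloxy)-3-[6-(1,3-dioxolan-2-yl)-2,3-dimethoxyphenyl]-2-hydroxy-4-methoxybenzaldehyde
Product: 15 tert-butyl 3-{6-(benzyloxy)-3-[6-(1,3-dioxolan-2-yl)-2,3-dimethoxyphenyl]-2-hydroxy-4-methoxyphenyl}-3-hydroxypropanoate
Conditions: t-BuOAc (3.2 equiv), LiN(SiMe3)2 (3.3 equiv), THF, −78 °C; then 14, −78 to −40 °C; sat. aq NH4Cl
Reagents that add atoms: tert-butyl acetate, CC(=O)OC(C)(C)C
Why: Aldol addition of the lithium enolate of tert-butyl acetate, in which the first equivalent is spent on the phenol and the new carbinol centre needs no control because the next step oxidises it.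

Step 7
Reactants: 15 tert-butyl 3-{6-(benzyloxy)-3-[6-(1,3-dioxolan-2-yl)-2,3-dimethoxyphenyl]-2-hydroxy-4-methoxyphenyl}-3-hydroxypropanoate
Product: 16 tert-butyl 3-{6-(benzyloxy)-3-[6-(1,3-dioxolan-2-yl)-2,3-dimethoxyphenyl]-2-hydroxy-4-methoxyphenyl}-3-oxopropanoate
Conditions: activated MnO2 (15 equiv), CH2Cl2, rt
Reagents that add atoms: none
Why: Chemoselective MnO2 oxidation of an electron-rich benzylic alcohol, mild enough for the free phenol, the dioxolane and the benzyl ether, giving a ketone that is stabilised by a hydrogen bond from the C8a'' OH.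

Step 8
Reactants: 17 syringaldehyde
Product: 18 4-(benzyloxy)-3,5-dimethoxybenzaldehyde
Conditions: BnBr (1.1 equiv), K2CO3, DMF, 60 °C
Reagents that add atoms: benzyl bromide, BrCc1ccccc1
Why: Williamson ether synthesis on the only phenol, which masks the para OH that would otherwise quench the amine catalysts and make C2'' labile later on.

Step 9
Reactants: 16 tert-butyl 3-{6-(benzyloxy)-3-[6-(1,3-dioxolan-2-yl)-2,3-dimethoxyphenyl]-2-hydroxy-4-methoxyphenyl}-3-oxopropanoate; 18 4-(benzyloxy)-3,5-dimethoxybenzaldehyde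
Product: 19 tert-butyl 2-{6-(benzyloxy)-3-[6-(1,3-dioxolan-2-yl)-2,3-dimethoxyphenyl]-2-hydroxy-4-methoxybenzoyl}-3-[4-(benzyloxy)-3,5-dimethoxyphenyl]prop-2-enoate
Conditions: piperidine (20 mol %), AcOH (20 mol %), 4 Å molecular sieves, toluene, rt
Reagents that add atoms: none
Why: Knoevenagel condensation under buffered piperidinium acetate catalysis, forming C2''–C3'' while the ketone-chelated C8a'' phenol and the low temperature hold back uncatalysed ring closure and the weak buffer leaves the dioxolane intact.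

Step 10
Reactants: 19 tert-butyl 2-{6-(benzyloxy)-3-[6-(1,3-dioxolan-2-yl)-2,3-dimethoxyphenyl]-2-hydroxy-4-methoxybenzoyl}-3-[4-(benzyloxy)-3,5-dimethoxyphenyl]prop-2-enoate
Product: 22 2-{(2S)-5-(benzyloxy)-2-[4-(benzyloxy)-3,5-dimethoxyphenyl]-7-methoxy-4-oxochroman-8-yl}-3,4-dimethoxybenzaldehyde, via chromanone ester 20 (not isolated), via dioxolane flavanone 21 (not isolated)
Conditions: quinidine- or quinine-derived 3,5-(CF3)2C6H3 thiourea (10 mol %, pseudo-enantiomer chosen for the (2S) product), toluene, −25 °C; then TsOH·H2O (1 equiv), 80 °C; then acetone–H2O, rt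
Reagents that add atoms: water, O
Why: Bifunctional cinchona-thiourea catalysis of the intramolecular oxa-Michael addition to an alkylidene β-ketoester (thiourea binds the dicarbonyl, quinuclidine activates the C8a'' OH) closes ring F 6-endo-trig on one alkene face and sets C2'' as S under catalyst control, after which TsOH removes the tert-butyl group as isobutene, the β-keto acid loses CO2, and aqueous acid frees the aldehyde only once the C8a'' oxygen is locked in ring F and can no longer form a lactol.

Step 11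
Reactants: 23 1-(2,6-dihydroxy-4-methoxyphenyl)ethan-1-one
Product: 24 1-[2-(benzyloxy)-6-hydroxy-4-methoxyphenyl]ethan-1-one
Conditions: BnBr (1.0 equiv), K2CO3, acetone, reflux
Reagents that add atoms: benzyl bromide, BrCc1ccccc1
Why: Williamson ether synthesis on a symmetrical diol that stops at the monoether because the remaining OH is strongly chelated to the ketone and inert to K2CO3 and BnBr.

Step 12
Reactants: 24 1-[2-(benzyloxy)-6-hydroxy-4-methoxyphenyl]ethan-1-one
Product: 25 tert-butyl 3-[2-(benzyloxy)-6-hydroxy-4-methoxyphenyl]-3-oxopropanoate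
Conditions: LiN(SiMe3)2 (3.3 equiv), THF, −78 °C; Boc2O (1.1 equiv), −78 to 0 °C; sat. aq NH4Cl
Reagents that add atoms: di-tert-butyl dicarbonate, CC(C)(C)OC(=O)OC(=O)OC(C)(C)C
Why: Claisen-type C-acylation of the phenoxide–enolate dianion at its more reactive carbon terminus, with any aryl carbonate formed at oxygen funnelled to the same product by a Baker–Venkataraman-type O-to-C transfer and the third equivalent of base taken up by the acidic product.

Step 13
Reactants: 22 2-{(2S)-5-(benzyloxy)-2-[4-(benzyloxy)-3,5-dimethoxyphenyl]-7-methoxy-4-oxochroman-8-yl}-3,4-dimethoxybenzaldehyde; 25 tert-butyl 3-[2-(benzyloxy)-6-hydroxy-4-methoxyphenyl]-3-oxopropanoate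
Product: 26 tert-butyl 2-[2-(benzyloxy)-6-hydroxy-4-methoxybenzoyl]-3-(2-{(2S)-5-(benzyloxy)-2-[4-(benzyloxy)-3,5-dimethoxyphenyl]-7-methoxy-4-oxochroman-8-yl}-3,4-dimethoxyphenyl)prop-2-enoate
Conditions: piperidine (20 mol %), AcOH (20 mol %), 4 Å molecular sieves, toluene, rt to 40 °C
Reagents that add atoms: none
Why: Knoevenagel condensation forming C2–C3, chemoselective because the β-ketoester is far more acidic than the C3'' methylene of ring F, and run in a buffer too weak to open ring F by retro-oxa-Michael reaction.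

Step 14
Reactants: 26 tert-butyl 2-[2-(benzyloxy)-6-hydroxy-4-methoxybenzoyl]-3-(2-{(2S)-5-(benzyloxy)-2-[4-(benzyloxy)-3,5-dimethoxyphenyl]-7-methoxy-4-oxochroman-8-yl}-3,4-dimethoxyphenyl)prop-2-enoate
Product: 28 (2S)-5-(benzyloxy)-2-(2-{(2S)-5-(benzyloxy)-2-[4-(benzyloxy)-3,5-dimethoxyphenyl]-7-methoxy-4-oxochroman-8-yl}-3,4-dimethoxyphenyl)-7-methoxychroman-4-one, via biflavanone ester 27 (not isolated)
Conditions: quinidine- or quinine-derived 3,5-(CF3)2C6H3 thiourea (20 mol %, pseudo-enantiomer giving S at C2), toluene, −25 °C; then TsOH·H2O (1 equiv), 80 °C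
Reagents that add atoms: none
Why: The same cinchona-thiourea oxa-Michael addition closes ring C 6-endo-trig and sets C2 as S under catalyst control, the unactivated ring F staying closed, and acid-induced loss of isobutene and CO2 then removes the activating ester.

Step 15
Reactants: 28 (2S)-5-(benzyloxy)-2-(2-{(2S)-5-(benzyloxy)-2-[4-(benzyloxy)-3,5-dimethoxyphenyl]-7-methoxy-4-oxochroman-8-yl}-3,4-dimethoxyphenyl)-7-methoxychroman-4-one
Product: 29 (2S)-5-hydroxy-2-(2-{(2S)-5-hydroxy-2-(4-hydroxy-3,5-dimethoxyphenyl)-7-methoxy-4-oxochroman-8-yl}-3,4-dimethoxyphenyl)-7-methoxychroman-4-one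
Conditions: H2 (1 atm), Pd/C (10 wt %), EtOAc–MeOH, rt
Reagents that add atoms: none
Why: Catalytic hydrogenolysis of the three aryl benzyl ethers under neutral conditions, standard for flavanones, which avoids the base-induced racemisation that a free para-hydroxyphenyl group at C2'' would allow.

**Compound list**
1 | 2-bromo-3,4-dimethoxybenzaldehyde | COc1ccc(C=O)c(Br)c1OC | starting material
2 | 2-(2-bromo-3,4-dimethoxyphenyl)-1,3-dioxolane | COc1ccc(C2OCCO2)c(Br)c1OC | intermediate
3 | chloroacetaldehyde dimethyl acetal | COC(CCl)OC | starting material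
4 | lithium methoxyacetylide | [Li]C#COC | intermediate
5 | methoxyethynylzinc chloride | Cl[Zn]C#COC | intermediate
6 | 2-[3,4-dimethoxy-2-(methoxyethynyl)phenyl]-1,3-dioxolane | COC#Cc1c(OC)c(OC)ccc1C1OCCO1 | intermediate
7 | 3-ethoxycyclobut-2-en-1-one | CCOC1=CC(=O)C1 | starting material
8 | 3-(benzyloxy)cyclobut-2-en-1-one | O=C1C=C(OCc2ccccc2)C1 | intermediate
9 | 3-(benzyloxy)buta-1,3-dien-1-one | O=C=CC(=C)OCc1ccccc1 | intermediate
10 | 4-[1-(benzyloxy)ethenyl]-2-[6-(1,3-dioxolan-2-yl)-2,3-dimethoxyphenyl]-3-methoxycyclobut-2-en-1-one (racemic) | O=C1C(c2c(OC)c(OC)ccc2C2OCCO2)=C(OC)C1C(=C)OCc1ccccc1 | intermediate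
11 | (3E)-5-(benzyloxy)-2-[6-(1,3-dioxolan-2-yl)-2,3-dimethoxyphenyl]-3-methoxyhexa-1,3,5-trien-1-one | O=C=C(c1c(OC)c(OC)ccc1C1OCCO1)/C(OC)=C\C(=C)OCc1ccccc1 | intermediate
12 | 5-(benzyloxy)-2-[6-(1,3-dioxolan-2-yl)-2,3-dimethoxyphenyl]-3-methoxycyclohexa-2,4-dien-1-one | O=C1CC(OCc2ccccc2)=CC(OC)=C1c1c(OC)c(OC)ccc1C1OCCO1 | intermediate
13 | 5-(benzyloxy)-2-[6-(1,3-dioxolan-2-yl)-2,3-dimethoxyphenyl]-3-methoxyphenol (axis racemic) | COc1ccc(C2OCCO2)c(-c2c(OC)cc(OCc3ccccc3)cc2O)c1OC | intermediate
14 | 6-(benzyloxy)-3-[6-(1,3-dioxolan-2-yl)-2,3-dimethoxyphenyl]-2-hydroxy-4-methoxybenzaldehyde | COc1ccc(C2OCCO2)c(-c2c(OC)cc(OCc3ccccc3)c(C=O)c2O)c1OC | intermediate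
15 | tert-butyl 3-{6-(benzyloxy)-3-[6-(1,3-dioxolan-2-yl)-2,3-dimethoxyphenyl]-2-hydroxy-4-methoxyphenyl}-3-hydroxypropanoate (carbinol centre uncontrolled) | COc1ccc(C2OCCO2)c(-c2c(OC)cc(OCc3ccccc3)c(C(O)CC(=O)OC(C)(C)C)c2O)c1OC | intermediate
16 | tert-butyl 3-{6-(benzyloxy)-3-[6-(1,3-dioxolan-2-yl)-2,3-dimethoxyphenyl]-2-hydroxy-4-methoxyphenyl}-3-oxopropanoate | COc1ccc(C2OCCO2)c(-c2c(OC)cc(OCc3ccccc3)c(C(=O)CC(=O)OC(C)(C)C)c2O)c1OC | intermediate
17 | syringaldehyde | COc1cc(C=O)cc(OC)c1O | starting material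
18 | 4-(benzyloxy)-3,5-dimethoxybenzaldehyde | COc1cc(C=O)cc(OC)c1OCc1ccccc1 | intermediate
19 | tert-butyl 2-{6-(benzyloxy)-3-[6-(1,3-dioxolan-2-yl)-2,3-dimethoxyphenyl]-2-hydroxy-4-methoxybenzoyl}-3-[4-(benzyloxy)-3,5-dimethoxyphenyl]prop-2-enoate (alkene geometry not assigned) | COc1ccc(C2OCCO2)c(-c2c(OC)cc(OCc3ccccc3)c(C(=O)C(=Cc3cc(OC)c(OCc4ccccc4)c(OC)c3)C(=O)OC(C)(C)C)c2O)c1OC | intermediate
20 | tert-butyl (2S)-5-(benzyloxy)-2-[4-(benzyloxy)-3,5-dimethoxyphenyl]-8-[6-(1,3-dioxolan-2-yl)-2,3-dimethoxyphenyl]-7-methoxy-4-oxochromane-3-carboxylate (C3 labile) | COc1ccc(C2OCCO2)c(-c2c(OC)cc(OCc3ccccc3)c3c2O[C@H](c2cc(OC)c(OCc4ccccc4)c(OC)c2)C(C(=O)OC(C)(C)C)C3=O)c1OC | intermediate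
21 | (2S)-5-(benzyloxy)-2-[4-(benzyloxy)-3,5-dimethoxyphenyl]-8-[6-(1,3-dioxolan-2-yl)-2,3-dimethoxyphenyl]-7-methoxychroman-4-one | COc1ccc(C2OCCO2)c(-c2c(OC)cc(OCc3ccccc3)c3c2O[C@H](c2cc(OC)c(OCc4ccccc4)c(OC)c2)CC3=O)c1OC | intermediate
22 | 2-{(2S)-5-(benzyloxy)-2-[4-(benzyloxy)-3,5-dimethoxyphenyl]-7-methoxy-4-oxochroman-8-yl}-3,4-dimethoxybenzaldehyde | COc1ccc(C=O)c(-c2c(OC)cc(OCc3ccccc3)c3c2O[C@H](c2cc(OC)c(OCc4ccccc4)c(OC)c2)CC3=O)c1OC | intermediate
23 | 1-(2,6-dihydroxy-4-methoxyphenyl)ethan-1-one | COc1cc(O)c(C(C)=O)c(O)c1 | starting material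
24 | 1-[2-(benzyloxy)-6-hydroxy-4-methoxyphenyl]ethan-1-one | COc1cc(O)c(C(C)=O)c(OCc2ccccc2)c1 | intermediate
25 | tert-butyl 3-[2-(benzyloxy)-6-hydroxy-4-methoxyphenyl]-3-oxopropanoate | COc1cc(O)c(C(=O)CC(=O)OC(C)(C)C)c(OCc2ccccc2)c1 | intermediate
26 | tert-butyl 2-[2-(benzyloxy)-6-hydroxy-4-methoxybenzoyl]-3-(2-{(2S)-5-(benzyloxy)-2-[4-(benzyloxy)-3,5-dimethoxyphenyl]-7-methoxy-4-oxochroman-8-yl}-3,4-dimethoxyphenyl)prop-2-enoate (alkene geometry not assigned) | COc1cc(O)c(C(=O)C(=Cc2ccc(OC)c(OC)c2-c2c(OC)cc(OCc3ccccc3)c3c2O[C@H](c2cc(OC)c(OCc4ccccc4)c(OC)c2)CC3=O)C(=O)OC(C)(C)C)c(OCc2ccccc2)c1 | intermediate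
27 | tert-butyl (2S)-5-(benzyloxy)-2-(2-{(2S)-5-(benzyloxy)-2-[4-(benzyloxy)-3,5-dimethoxyphenyl]-7-methoxy-4-oxochroman-8-yl}-3,4-dimethoxyphenyl)-7-methoxy-4-oxochromane-3-carboxylate (C3 labile) | COc1cc(OCc2ccccc2)c2c(c1)O[C@H](c1ccc(OC)c(OC)c1-c1c(OC)cc(OCc3ccccc3)c3c1O[C@H](c1cc(OC)c(OCc4ccccc4)c(OC)c1)CC3=O)C(C(=O)OC(C)(C)C)C2=O | intermediate
28 | (2S)-5-(benzyloxy)-2-(2-{(2S)-5-(benzyloxy)-2-[4-(benzyloxy)-3,5-dimethoxyphenyl]-7-methoxy-4-oxochroman-8-yl}-3,4-dimethoxyphenyl)-7-methoxychroman-4-one | COc1cc(OCc2ccccc2)c2c(c1)O[C@H](c1ccc(OC)c(OC)c1-c1c(OC)cc(OCc3ccccc3)c3c1O[C@H](c1cc(OC)c(OCc4ccccc4)c(OC)c1)CC3=O)CC2=O | intermediate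
29 | (2S)-5-hydroxy-2-(2-{(2S)-5-hydroxy-2-(4-hydroxy-3,5-dimethoxyphenyl)-7-methoxy-4-oxochroman-8-yl}-3,4-dimethoxyphenyl)-7-methoxychroman-4-one (CNP0229789.1) | COc1cc(O)c2c(c1)O[C@H](c1ccc(OC)c(OC)c1-c1c(OC)cc(O)c3c1O[C@H](c1cc(OC)c(O)c(OC)c1)CC3=O)CC2=O | target

**Step count**
Total: 15 steps. Longest linear sequence: 11 steps (1, 2, 4, 5, 6, 7, 9, 10, 13, 14, 15).

**Steps most likely to fail**

Step 4. The vinylogous-ester cyclobutenone may open too slowly. Thermal decay of the ynol ether, self-reaction of the ketene, or its capture by the product phenol could then outrun cycloaddition at the shielded alkyne carbon.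

The fallback gives up the ring construction and makes C2'–C8'' by Suzuki–Miyaura coupling. Ring D is taken from a building block whose oxygens are already told apart by chelation. It sets out from 2 and 24.
- Bromine–lithium exchange on 2 (n-BuLi, THF, −78 °C) and quenching with B(OiPr)3 should give [6-(1,3-dioxolan-2-yl)-2,3-dimethoxyphenyl]boronic acid F1.
- Iodination of 24 ortho to its free phenol (NIS, catalytic TFA, MeCN) should give 1-[6-(benzyloxy)-2-hydroxy-3-iodo-4-methoxyphenyl]ethan-1-one F2.
- Coupling of the two with Pd(OAc)2, SPhos and K3PO4 in toluene–water at 100 °C should give 1-{6-(benzyloxy)-3-[6-(1,3-dioxolan-2-yl)-2,3-dimethoxyphenyl]-2-hydroxy-4-methoxyphenyl}ethan-1-one F3.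
- Carboxylation of F3 with LiN(SiMe3)2 and Boc2O, as in step 12, comes back to the route at 16.

Step 14. Facial selectivity may be poor, because the β-aryl group of the acceptor carries a whole flavanone in its ortho position and the catalyst may be mismatched with the axis and with C2''. Uncatalysed closure may already start during step 13. The second acid treatment may also erode C2''.

The fallback drops catalyst control at C2 and relies on separation, since the fixed C2'' centre makes the C2 epimers diastereomers. It sets out from 26.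
- Ring C is closed with catalytic Et3N in toluene at rt, and 27 is separated by chromatography from its epimer, tert-butyl (2R)-5-(benzyloxy)-2-(2-{(2S)-5-(benzyloxy)-2-[4-(benzyloxy)-3,5-dimethoxyphenyl]-7-methoxy-4-oxochroman-8-yl}-3,4-dimethoxyphenyl)-7-methoxy-4-oxochromane-3-carboxylate F4.
- F4 is returned to the amine. Retro-oxa-Michael reaction and re-addition through the stabilised β-ketoester enolate restore the mixture, while the unactivated ring F stays closed.
- Isolated 27 is treated with TsOH·H2O in toluene and comes back to the route at 28.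

Step 2. Oxidative addition into the hindered, electron-rich bromide may be slow. Decay or hydration of the zinc acetylide and of the ynol ether could then take over at the temperature needed.

The fallback builds the triple bond by elimination instead of coupling. It sets out from 2.
- Bromine–lithium exchange (n-BuLi, THF, −78 °C) and acylation with N-methoxy-N-methyl-2-methoxyacetamide should give 1-[6-(1,3-dioxolan-2-yl)-2,3-dimethoxyphenyl]-2-methoxyethan-1-one F5.
- Enolisation with KN(SiMe3)2 and trapping with PhNTf2 should give 1-[6-(1,3-dioxolan-2-yl)-2,3-dimethoxyphenyl]-2-methoxyethenyl trifluoromethanesulfonate F6.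
- Elimination with KOtBu in THF (−78 °C to rt) comes back to the route at 6.

**Further compounds**
F1 | step 4 | [6-(1,3-dioxolan-2-yl)-2,3-dimethoxyphenyl]boronic acid | OB(O)c1c(OC)c(OC)ccc1C1OCCO1
F2 | step 4 | 1-[6-(benzyloxy)-2-hydroxy-3-iodo-4-methoxyphenyl]ethan-1-one | CC(=O)c1c(O)c(I)c(OC)cc1OCc1ccccc1
F3 | step 4 | 1-{6-(benzyloxy)-3-[6-(1,3-dioxolan-2-yl)-2,3-dimethoxyphenyl]-2-hydroxy-4-methoxyphenyl}ethan-1-one | COc1ccc(C2OCCO2)c(-c2c(OC)cc(OCc3ccccc3)c(C(C)=O)c2O)c1OC
F4 | step 14 | tert-butyl (2R)-5-(benzyloxy)-2-(2-{(2S)-5-(benzyloxy)-2-[4-(benzyloxy)-3,5-dimethoxyphenyl]-7-methoxy-4-oxochroman-8-yl}-3,4-dimethoxyphenyl)-7-methoxy-4-oxochromane-3-carboxylate | COc1cc(OCc2ccccc2)c2c(c1)O[C@@H](c1ccc(OC)c(OC)c1-c1c(OC)cc(OCc3ccccc3)c3c1O[C@H](c1cc(OC)c(OCc4ccccc4)c(OC)c1)CC3=O)C(C(=O)OC(C)(C)C)C2=O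
F5 | step 2 | 1-[6-(1,3-dioxolan-2-yl)-2,3-dimethoxyphenyl]-2-methoxyethan-1-one | COCC(=O)c1c(OC)c(OC)ccc1C1OCCO1
F6 | step 2 | 1-[6-(1,3-dioxolan-2-yl)-2,3-dimethoxyphenyl]-2-methoxyethenyl trifluoromethanesulfonate | COC=C(OS(=O)(=O)C(F)(F)F)c1c(OC)c(OC)ccc1C1OCCO1
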